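Look first at the early seconds of the flasks set down here.

| setting | Saturday's | Monday's | Tuesday's | Sunday's |
|---|---|---|---|---|
| starting material | 11 mM | 11 mM (in portions, 5, over 8.0 s) | 11 mM | 11 mM (fed, over 8.0 s) |
| first nucleophile | 11.5 mM (fed, over 8.0 s) | 11.5 mM | 11.5 mM | 11.5 mM |
| solid second nucleophile | 55.0 mM | 55.0 mM | 55.0 mM | 55.0 mM |
| time | 20 s | 20 s | 20 s | 20 s |
| remark | all else is in the flask from the start; the feed brings no volume worth counting | first portion at the start, last at 8.0 s | everything together at the start | all else is in the flask from the start; the feed brings no volume worth counting |

    second nucleophile + intermediate → other capture product (k1 = 66.5 L mol⁻¹ s⁻¹)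
    starting material + target → side product (k2 = 5.71 L mol⁻¹ s⁻¹)
    first nucleophile + intermediate → target (k3 = 318 L mol⁻¹ s⁻¹)
    first nucleophile ⇌ dormant form (K4 = 11, k4 = 0.378 s⁻¹)
    solid second nucleophile ⇌ second nucleophile, rate k5*(cs5 - [second nucleophile]) while solid is left; crystals form when [second nucleophile] > cs5 (cs5 = 2.2 mM, k5 = 0.283 s⁻¹)
    starting material ⇌ intermediate (K6 = 0.0595, k6 = 0.946 s⁻¹)

- in percentages every species weighs as the starting material in it: one side product counts as two
- as a solid, counted per litre of solution: solid second nucleophile
- at the start none of the solid second nucleophile is in solution
- run time (Saturday's): 20 s

1. which flask leads in amount of side product, in percent of the starting material charged ("all alike" within 1.5 percentage points) (Saturday's / Monday's / Tuesday's / Sunday's / all alike)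
2. how much side product is there at the end, in percent of the starting material charged: Saturday's
3. how much side product is there at the end, in percent of the starting material charged: Monday's
4. how much side product is there at the end, in percent of the starting material charged: Tuesday's
5. how much side product is there at the end, in percent of the starting material charged: Sunday's

**Turned round.** Ask what a tie would demand. Write a, p and o for starting material, target and side product as shares of the charge. One side product holds two starting materials, so o grows at a·p/τ, where τ, the overlap clock, is one over twice the side-product rate constant times the starting-material charge: 7.96 s. A tie then needs the mean a·p of the flasks to give, over 20 s, values of o within 1.5 percentage points.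

**The burst.** Intermediate stays near equilibrium with starting material, since its return at 15.9 s⁻¹ is faster than capture at 3.66 s⁻¹. Free first nucleophile relaxes into the dormant form, its resting state, at λ = 0.412 s⁻¹. Integrating capture over that relaxation, with the free first nucleophile taken as falling to zero, gives my estimate of the burst number b = 0.528.

For Tuesday's flask this estimate puts a at 0.590 and p at 0.410 after the burst, with capture into target as the one loss counted, an overlap of 0.242. For Sunday's flask, where the starting material arrives over 8.0 s, I divide b by λ times that time, which gives 0.160 and an overlap of 0.126.

As the mean of a·p over the run I guess half of that overlap. That gives me 30.4% for Tuesday's and 15.8% for Sunday's, a gap of 15 points against the margin of 1.5 points. For Saturday's flask I keep b and delay the overlap by half the feed, which gives me 24.3%. I treat Monday's as Sunday's.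

**The forecast.** It names Tuesday's, with 27% for Saturday's, 18% for Monday's, 31% for Tuesday's and 17% for Sunday's, on the ground that “dosing the starting material lets the nucleophile go dormant first”.

**The flask.** The simulation names Tuesday's: 25.4% for Saturday's, 17.3% for Monday's, 29.8% for Tuesday's, 16.3% for Sunday's.

**Clock again.** In Saturday's flask from 8.00 s to 20.0 s, the mean a and p on τ give 18 points, and side product gains 18 points. Sunday's flask, read later, goes from a = 58.2% and p = 14.0% at 20.0 s to 26.2% and 15.6% at 50.0 s. The clock adds 24 points to 16.3%, making 39.9%, and that flask reads 39.0%.

The rate constants are those of an exercise.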